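## The problem

Compound 15 is an achiral, twofold-symmetric dimer: two 2-hydroxy-5-methoxy-6-methyl-1,4-benzoquinone rings are joined through their C3 carbons by an unbranched tetradecane-1,14-diyl chain, with no ring fusion and no stereocentre. The task is therefore one of regiochemistry and oxidation level. Every ring carbon is substituted and four of the six bear oxygen; only the C5 oxygen is methylated, the C2 oxygen must end as a free enolic hydroxyl, and C1 and C4 must end as the quinone carbonyls. Methyl (C6) and chain (C3) are para to each other and each is flanked by two oxygens, a pattern that substitution on a preformed arene does not deliver cleanly. The hydroxyquinone is a vinylogous acid carrying a vinylogous methyl ester: strong base or nucleophiles can displace the methoxy group, basic peroxide degrades the ring, and the reduced benzene-1,2,4-triol form 14 is air-sensitive, so the quinone should be unveiled last under mild, non-basic conditions. The saturated C14 linker has no handle for a late union, which favours carrying it in from a purchased α,ω-difunctional chain. The enabling feature appears when each ring is numbered C1 (C=O beside C–OH), C2 (C–OH), C3 (chain), C4 (C=O), C5 (C–OMe), C6 (C–Me): the C3–C4 edge with its chain and oxygen is the two carbons of a 1-siloxyalkyne, C2 with its hydroxyl is a ketene carbonyl carbon, and C5, C6 and C1 with methoxy, methyl and oxygen are C2, C3 and C4 of a cyclobutenone. Because the rings are identical and remote, one α,ω-bis(siloxyalkyne) 8 can take up two molecules of cyclobutenone 5 and close both arenes in one operation.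

## Retrosynthesis

**15 ⇒ 14 ⇒ 13 (no skeletal bond cut).** Target 15 is traced to bis(triol) 14 by two-electron reduction of each ring, and 14 to the tetrasilyl ether 13 by placing silicon on the C1 and C4 oxygens. Leaving the redox step to the end is preferred over carrying a quinone through C–C bond formation, since the quinone tolerates neither heat with nucleophiles nor organometallics. In 13 the four oxygens of each ring are already distinct (free OH at C2, silyl ethers at C1 and C4, methyl ether at C5), so no selective methylation or selective oxidation is needed. The forward steps must cleave four aryl silyl ethers without touching the methyl ether, and oxidise without demethylation.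

**13 ⇒ 8 + 2 × 5 (key disconnection).** In each ring the C2–C3 and C4–C5 bonds are cut, together with the C1–C2 bond that is opened and re-closed in the electrocyclic sequence. The neighbouring cuts, at the aryl–chain bond or inside the chain, leave a hexasubstituted arene with four differentiated oxygens to be made separately. This cut breaks the arene down into a four-membered ring and an alkyne, and attaches the chain in the same event. The precursors are the acyclic, stereochemically featureless diyne 8 and the small racemic cyclobutenone 5. The forward reaction must run a thermal cascade cleanly at both chain ends, with complete regiocontrol in the ketene–ynol ether cycloaddition.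

**8 ⇒ 7 ⇒ 6.** The O–Si bonds of 8 are cut to the dilithium bis(ynolate) 7. In 7, excising C2 and C17 (C1–C2, C2–C3 and their mirror bonds) leads to the C16 diester 6. A route through a terminal C18 diyne would first require that diyne to be made; the ester homologation uses a purchasable diester directly and reaches 8 in one flask. The forward reaction must complete a one-carbon insertion twice in one molecule and silylate the ynolate on oxygen, not carbon.

**5 ⇒ 3 ⇒ 2 ⇒ 1.** The C3–CH3 bond of 5 is cut with a 1,3-carbonyl transposition, leading through alkoxide 4 to the vinylogous ester 3. Cutting O–Si gives hydroxycyclobutenone 2, and cutting the C4–H bond gives dimethyl squarate 1. Hydride goes in first so that the oxygen-bearing sp3 carbon is fixed before the methyl group is introduced. Since that carbon neighbours both the old and the new carbonyl position, the transposition can give only the 2-methoxy-3-methyl arrangement. In the reverse order the hydride would attack the more electrophilic carbonyl of the intermediate dione, and methyl and methoxy would be interchanged in the final arene.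

## Roads not taken

**Alternative 1:** The cut is at the two benzylic C–C bonds of the linker, drawn as alkenes. The bis-ylide from dodecane-1,12-diylbis(triphenylphosphonium) dibromide A1 would condense with two molecules of 2,3,6-tris(benzyloxy)-5-methoxy-4-methylbenzaldehyde A2 to give the (1Z,13Z)-diene A3.
- Merits: the Wittig union is dependable and its alkene geometry is irrelevant. One catalytic hydrogenation would saturate A3 and remove all six benzyl groups, arriving at 14 without fluoride. Both fragments are robust.
- Weak points: A2 is a pentasubstituted benzaldehyde with both ortho positions blocked, so the ylide meets a hindered carbonyl twice. More seriously, making A2 means building the hexasubstituted, four-oxygen arene with its oxygens differentiated, which is the central problem of the target and which the disconnection leaves unsolved and adds as a multistep arene synthesis.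
- Comparison: the fragment union is more certain than a two-fold thermal cascade, and A1 and A2 are easier to handle than siloxyalkyne 8. Against that, the chosen plan makes ring and ring–chain bond in one step from a C4 ring and an acyclic diyne, places every substituent by mechanism, and reaches 15 in a six-step longest sequence.

**Alternative 2:** The cut is inside each ring at two C–C bonds of a cyclohexane-1,3-dione. The bis(enone) (4E,20E)-tetracosa-4,20-diene-3,22-dione A4 and two equivalents of dimethyl malonate A5 under alkoxide would undergo Michael addition at each β-carbon and Dieckmann closure of the ethyl ketone enolate onto an ester, then saponification and decarboxylation, to give 5,5'-(tetradecane-1,14-diyl)bis(3-hydroxy-2-methylcyclohex-2-en-1-one) A6.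
- Merits: commodity reagents, no protecting groups, easy scale-up, and the para relationship of methyl and chain is set correctly.
- Weak points: A6 carries only two of the four oxygens per ring and is at the wrong oxidation level. After aromatisation, two more C–O bonds would have to be installed next to the chain, and one of two nearly equivalent hydroxyls (one beside methyl, one beside the chain) would then need selective methylation, with no controlling element in the structure.
- Comparison: the ring-forming step itself is more robust and cheaper than the chosen one. The chosen plan sets against this that all four oxygens emerge differentiated at the moment the ring forms, so no late oxidation or selective methylation is needed.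

**Alternative 3:** The cut is at two alkene bonds inside the linker. A ruthenium alkylidene catalyst would open cis-cyclooctene A8 and cap both ends with 1,2,4-tris(benzyloxy)-3-(but-3-en-1-yl)-5-methoxy-6-methylbenzene A7 to give the (3E,11E)-diene A9.
- Merits: metathesis tolerates the functionality, the alkene geometry is irrelevant, and one hydrogenation would again lead to 14.
- Weak points: ring-opening polymerisation of A8 competes with capping, so products containing two or more cyclooctene units (each eight carbons longer) and the homodimer of A7 are expected beside A9. The linker length, the one feature that defines the chain, would be under statistical control, and the homologues would be hard to separate. A7 also requires the same hexasubstituted arene synthesis as in Alternative 1.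
- Comparison: the catalytic step is milder than heating a siloxyalkyne and the route is modular in chain length. The chosen plan sets against this a linker length fixed by the purchased C16 diester 6 and no separate arene synthesis.

Key step: step 5

Remark: cyclobutenes 2–5 are racemic and 10 and 12 form as stereoisomer mixtures; every such centre becomes an aromatic sp2 carbon in step 5, so no stereocontrol is planned. Diethyl hexadecanedioate 6 is taken as a purchasable diester.

## Route

Step 1
Reactants: 1 dimethyl squarate (3,4-dimethoxycyclobut-3-ene-1,2-dione)
Product: 2 rac-4-hydroxy-2,3-dimethoxycyclobut-2-en-1-one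
Conditions: LiAlH(Ot-Bu)3 (1.05 equiv), THF, −78 → −20 °C; H2O, 0 °C
Reagents that add atoms: none
Why: Chemoselective 1,2-hydride mono-reduction of a squarate diester with a hindered alkoxyaluminium hydride; after one hydride transfer the remaining carbonyl is a deactivated vinylogous ester and should not be reduced at low temperature. The new centre at C4 forms racemic and needs no control because it becomes an aromatic carbon in step 5.

Step 2
Reactants: 2 rac-4-hydroxy-2,3-dimethoxycyclobut-2-en-1-one
Product: 3 rac-4-(tert-butyldimethylsilyloxy)-2,3-dimethoxycyclobut-2-en-1-one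
Conditions: TBSCl, imidazole, DMF, 0 °C → rt
Reagents that add atoms: tert-butyldimethylsilyl chloride, CC(C)(C)[Si](C)(C)Cl
Why: Imidazole-mediated O-silylation of a secondary alcohol under non-acidic conditions, which avoids the acid-triggered loss of methanol to which 2 is prone. The silyl ether removes the acidic proton before the organolithium step and later serves as the outward-rotating donor in the ring opening.

Step 3
Reactants: 3 rac-4-(tert-butyldimethylsilyloxy)-2,3-dimethoxycyclobut-2-en-1-one
Product: 5 rac-4-(tert-butyldimethylsilyloxy)-2-methoxy-3-methylcyclobut-2-en-1-one, via lithium cyclobutenolate 4 (not isolated)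
Conditions: MeLi (1.1 equiv), THF, −78 °C; then 1 M aq. HCl added at −78 °C, → 0 °C
Reagents that add atoms: methyllithium, [Li]C; water, O
Why: Stork–Danheiser-type alkylative carbonyl transposition, as practised on 3-alkoxycyclobutenones: MeLi adds 1,2 to the only carbonyl to give 4, and aqueous acid ionises the tertiary allylic alcohol to a methoxy-stabilised cyclobutenyl cation, which water captures at the methoxy-bearing terminus and which collapses with loss of methanol to the enone. Because C4 neighbours both the old and the new carbonyl carbon, only the 2-methoxy-3-methyl isomer 5 can result; the cold acid quench is meant to outrun silyl migration in 4.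

Step 4
Reactants: 6 diethyl hexadecanedioate
Product: 8 1,18-bis(triisopropylsilyloxy)octadeca-1,17-diyne, via dilithium bis(ynolate) 7 (not isolated)
Conditions: CH2Br2, lithium 2,2,6,6-tetramethylpiperidide (LiTMP), THF, −78 °C; then n-BuLi, −78 → 25 °C; then TIPSCl, −78 → 0 °C; filtration through neutral alumina
Reagents that add atoms: dibromomethane, BrCBr; triisopropylsilyl chloride, CC(C)[Si](Cl)(C(C)C)C(C)C
Why: Kowalski ester homologation stopped at the ynolate and trapped on oxygen: LiCHBr2 adds to each ester, n-BuLi effects enolisation and bromine–lithium exchange, and the carbenoid undergoes 1,2-alkyl shift to ynolate 7. Bulky TIPSCl silylates ynolates on oxygen, whereas smaller silyl chlorides tend to give silylketenes. The two termini are fourteen methylenes apart and should react independently.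

Step 5
Reactants: 8 1,18-bis(triisopropylsilyloxy)octadeca-1,17-diyne; 5 rac-4-(tert-butyldimethylsilyloxy)-2-methoxy-3-methylcyclobut-2-en-1-one (2.4 equiv)
Product: 13 2,2'-(tetradecane-1,14-diyl)bis[6-(tert-butyldimethylsilyloxy)-4-methoxy-5-methyl-3-(triisopropylsilyloxy)phenol], via vinylketene 9 (not isolated), via bis(4-alkenylcyclobutenone) 10 (not isolated), via bis(dienylketene) 11 (not isolated), via bis(cyclohexa-2,4-dienone) 12 (not isolated)
Conditions: toluene (0.2 M in 8), 80 → 110 °C, Ar, sealed vessel
Reagents that add atoms: none
Why: This is a Danheiser benzannulation of a cyclobutenone with a siloxyalkyne, run at both termini of 8. Heating opens 5 by conrotatory 4π electrocyclic cleavage to vinylketene 9, the silyloxy group rotating outward. Each siloxyalkyne then adds to the ketene C=C in a [2+2] whose regiochemistry follows from polarity: the chain-bearing alkyne carbon, made nucleophilic by the silyloxy donor, bonds to the ketene carbonyl carbon (C2–C3) and the oxygen-bearing carbon to the methoxy-bearing ketene carbon (C4–C5), giving 10. A second 4π opening, with methoxy turning outward and the alkenyl arm inward, gives the Z-dienylketene 11. Each benzene ring is closed by thermally allowed disrotatory 6π electrocyclisation (six-membered, C1–C2 bond) to dienone 12, and enolisation delivers phenol 13. No stereocentre survives: the centres of 5, 10 and 12 are racemic and are erased on aromatisation. The only selectivity needed is regiochemical and is secured by the matched polarity of ketene and ynol ether; a modest excess of 5 should drive both ends to completion, and the phenolic hydroxyl, flanked by the chain and a silyl ether, is poorly placed to intercept surplus ketene.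

Step 6
Reactants: 13 2,2'-(tetradecane-1,14-diyl)bis[6-(tert-butyldimethylsilyloxy)-4-methoxy-5-methyl-3-(triisopropylsilyloxy)phenol]
Product: 14 3,3'-(tetradecane-1,14-diyl)bis(5-methoxy-6-methylbenzene-1,2,4-triol)
Conditions: TBAF (5 equiv), AcOH (5 equiv), degassed THF, 0 °C → rt, Ar; degassed aq. NH4Cl work-up; used crude
Reagents that add atoms: none
Why: Fluoride-induced cleavage of aryl silyl ethers, driven by the strong Si–F bond and the good phenoxide leaving group. The acetic acid buffer protonates each phenoxide as it forms, so the electron-rich triol is not held as its anion, and exclusion of air defers oxidation to step 7; the methyl ether is inert to fluoride.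

Step 7
Reactants: 14 3,3'-(tetradecane-1,14-diyl)bis(5-methoxy-6-methylbenzene-1,2,4-triol)
Product: 15 3,3'-(tetradecane-1,14-diyl)bis(2-hydroxy-5-methoxy-6-methylcyclohexa-2,5-diene-1,4-dione)
Conditions: FeCl3 (4.4 equiv), THF/H2O, 0 °C → rt
Reagents that add atoms: none
Why: Classical FeCl3 oxidation of a hydroxyhydroquinone to a 2-hydroxy-1,4-benzoquinone, as in the last stage of Thiele–Winter sequences: two one-electron transfers per ring convert the para-related C1 and C4 hydroxyls into the quinone carbonyls, while the C2 hydroxyl remains as the enol and the C5 methyl ether is untouched. The acidic medium keeps the product protonated and suppresses nucleophilic attack on the vinylogous ester.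

## Compound list

1 | dimethyl squarate (3,4-dimethoxycyclobut-3-ene-1,2-dione) | COC1=C(OC)C(=O)C1=O | starting material
2 | rac-4-hydroxy-2,3-dimethoxycyclobut-2-en-1-one | COC1=C(OC)C(O)C1=O | intermediate
3 | rac-4-(tert-butyldimethylsilyloxy)-2,3-dimethoxycyclobut-2-en-1-one | COC1=C(OC)C(O[Si](C)(C)C(C)(C)C)C1=O | intermediate
4 | lithium 4-(tert-butyldimethylsilyloxy)-2,3-dimethoxy-1-methylcyclobut-2-en-1-olate (racemic diastereomer mixture, not isolated) | [Li+].[O-]C1(C)C(OC)=C(OC)C1O[Si](C)(C)C(C)(C)C | intermediate
5 | rac-4-(tert-butyldimethylsilyloxy)-2-methoxy-3-methylcyclobut-2-en-1-one | COC1=C(C)C(O[Si](C)(C)C(C)(C)C)C1=O | intermediate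
6 | diethyl hexadecanedioate | CCOC(=O)CCCCCCCCCCCCCCC(=O)OCC | starting material
7 | dilithium octadeca-1,17-diyne-1,18-diolate (not isolated) | [Li+].[Li+].[O-]C#CCCCCCCCCCCCCCCC#C[O-] | intermediate
8 | 1,18-bis(triisopropylsilyloxy)octadeca-1,17-diyne | CC(C)[Si](OC#CCCCCCCCCCCCCCCC#CO[Si](C(C)C)(C(C)C)C(C)C)(C(C)C)C(C)C | intermediate
9 | (E)-4-(tert-butyldimethylsilyloxy)-2-methoxy-3-methylbuta-1,3-dien-1-one (not isolated) | COC(=C=O)/C(C)=C/O[Si](C)(C)C(C)(C)C | intermediate
10 | 2,2'-(tetradecane-1,14-diyl)bis{4-[(E)-1-(tert-butyldimethylsilyloxy)prop-1-en-2-yl]-4-methoxy-3-(triisopropylsilyloxy)cyclobut-2-en-1-one} (diastereomer mixture, not isolated) | O=C1C(CCCCCCCCCCCCCCC2=C(O[Si](C(C)C)(C(C)C)C(C)C)C(OC)(/C(C)=C/O[Si](C)(C)C(C)(C)C)C2=O)=C(O[Si](C(C)C)(C(C)C)C(C)C)C1(OC)/C(C)=C/O[Si](C)(C)C(C)(C)C | intermediate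
11 | 2,2'-(tetradecane-1,14-diyl)bis[(3Z,5E)-6-(tert-butyldimethylsilyloxy)-4-methoxy-5-methyl-3-(triisopropylsilyloxy)hexa-1,3,5-trien-1-one] (not isolated) | O=C=C(CCCCCCCCCCCCCCC(=C=O)/C(O[Si](C(C)C)(C(C)C)C(C)C)=C(OC)\C(C)=C\O[Si](C)(C)C(C)(C)C)/C(O[Si](C(C)C)(C(C)C)C(C)C)=C(OC)\C(C)=C\O[Si](C)(C)C(C)(C)C | intermediate
12 | 2,2'-(tetradecane-1,14-diyl)bis[6-(tert-butyldimethylsilyloxy)-4-methoxy-5-methyl-3-(triisopropylsilyloxy)cyclohexa-2,4-dien-1-one] (diastereomer mixture, not isolated) | O=C1C(CCCCCCCCCCCCCCC2=C(O[Si](C(C)C)(C(C)C)C(C)C)C(OC)=C(C)C(O[Si](C)(C)C(C)(C)C)C2=O)=C(O[Si](C(C)C)(C(C)C)C(C)C)C(OC)=C(C)C1O[Si](C)(C)C(C)(C)C | intermediate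
13 | 2,2'-(tetradecane-1,14-diyl)bis[6-(tert-butyldimethylsilyloxy)-4-methoxy-5-methyl-3-(triisopropylsilyloxy)phenol] | COc1c(C)c(O[Si](C)(C)C(C)(C)C)c(O)c(CCCCCCCCCCCCCCc2c(O)c(O[Si](C)(C)C(C)(C)C)c(C)c(OC)c2O[Si](C(C)C)(C(C)C)C(C)C)c1O[Si](C(C)C)(C(C)C)C(C)C | intermediate
14 | 3,3'-(tetradecane-1,14-diyl)bis(5-methoxy-6-methylbenzene-1,2,4-triol) | COc1c(C)c(O)c(O)c(CCCCCCCCCCCCCCc2c(O)c(O)c(C)c(OC)c2O)c1O | intermediate
15 | 3,3'-(tetradecane-1,14-diyl)bis(2-hydroxy-5-methoxy-6-methylcyclohexa-2,5-diene-1,4-dione) (CNP0278640.0) | COC1=C(C)C(=O)C(O)=C(CCCCCCCCCCCCCCC2=C(O)C(=O)C(C)=C(OC)C2=O)C1=O | target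

## Step count and risk

Total step count: 7 (steps 1–3 to the cyclobutenone, step 4 to the diyne, steps 5–7 for annulation and endgame).
Longest linear sequence: 6 steps (steps 1, 2, 3, 5, 6, 7).

**Step 5 (key step).** The most likely failure is that the two termini do not finish together. A vinylketene that finds no alkyne can acylate the phenolic hydroxyl of a ring already formed, or dimerise; because 5 must be the excess component in the two-directional mode, stoichiometry cannot suppress this. Prolonged heating to force the second annulation invites 1,3-silyl shift of the remaining siloxyalkyne to a silylketene and oxygen-to-oxygen silyl migration in the product. The fallback makes each ring one-directionally, with the alkyne in excess, and joins the halves afterwards; it sets out from 5 and returns at 13. Commercial ethyl non-8-enoate F1 would be taken through the homologation–silylation of step 4 to triisopropyl(dec-9-en-1-yn-1-yloxy)silane F2. Heating F2 (1.5 equiv) with 5 in toluene should give 6-(tert-butyldimethylsilyloxy)-4-methoxy-5-methyl-2-(oct-7-en-1-yl)-3-(triisopropylsilyloxy)phenol F3. Homodimerising olefin metathesis with the second-generation Grubbs catalyst (CH2Cl2, 40 °C) would join two molecules to 2,2'-(tetradec-7-ene-1,14-diyl)bis[6-(tert-butyldimethylsilyloxy)-4-methoxy-5-methyl-3-(triisopropylsilyloxy)phenol] F4 (E/Z mixture), and hydrogenation (H2, Pd/C, EtOAc) would saturate the linker to 13.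

**Step 3.** The most likely failure is 1,2 oxygen-to-oxygen silyl migration within alkoxide 4 before the quench (the new alkoxide sits next to the silyl ether), with partial loss of the silyl ether in the acid stage as a second risk. The fallback replaces the silyl group by an acetal that cannot migrate and carries it through its own annulation; it sets out from 2 and returns at 14. Protection of 2 with MOMCl/i-Pr2NEt (CH2Cl2, 0 °C) would give rac-2,3-dimethoxy-4-(methoxymethoxy)cyclobut-2-en-1-one F5. MeLi addition and hydrolysis with dilute aqueous oxalic acid would give rac-2-methoxy-4-(methoxymethoxy)-3-methylcyclobut-2-en-1-one F6. Heating F6 with 8 as in step 5 should give 2,2'-(tetradecane-1,14-diyl)bis[4-methoxy-6-(methoxymethoxy)-5-methyl-3-(triisopropylsilyloxy)phenol] F7, and TBAF/AcOH followed by HCl in degassed MeOH would remove silyl and acetal groups to reach 14.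

**Step 4.** The most likely failure is incomplete homologation at one terminus, since addition, enolisation, exchange and 1,2-shift must all succeed twice in one molecule, together with protonation of the ynolate before silylation and hydrolysis of the siloxyalkyne on purification. The fallback builds the ynolate by oxidising an acetylide, in separately purifiable stages; it sets out from 6 and returns at 8 through 7. Reduction of 6 with i-Bu2AlH (CH2Cl2, −78 °C) would give hexadecanedial F8. Ohira–Bestmann homologation (dimethyl (1-diazo-2-oxopropyl)phosphonate, K2CO3, MeOH) would give octadeca-1,17-diyne F9. Double deprotonation (n-BuLi, THF) and oxidation of the bis(acetylide) with lithium tert-butyl peroxide (from t-BuOOH and LiN(SiMe3)2, −78 → 0 °C) would give 7, which TIPSOTf would silylate to 8.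

**Step 6.** The most likely failure is autoxidation and oxidative coupling of the electron-rich phenoxides while fluoride is still present, followed by nucleophilic displacement of the methoxy group once quinone has formed prematurely. The fallback traps each phenoxide as an air-stable acetate; it sets out from 13 and returns at 14. Desilylation with TBAF in THF in the presence of Ac2O would give 3,3'-(tetradecane-1,14-diyl)bis(5-methoxy-6-methylbenzene-1,2,4-triyl) hexaacetate F10, which can be purified in air. Methanolysis with HCl in degassed MeOH would release 14 immediately before the oxidation of step 7.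

## Further compounds

F1 | step 5 | ethyl non-8-enoate | C=CCCCCCCC(=O)OCC
F2 | step 5 | triisopropyl(dec-9-en-1-yn-1-yloxy)silane | C=CCCCCCCC#CO[Si](C(C)C)(C(C)C)C(C)C
F3 | step 5 | 6-(tert-butyldimethylsilyloxy)-4-methoxy-5-methyl-2-(oct-7-en-1-yl)-3-(triisopropylsilyloxy)phenol | COc1c(C)c(O[Si](C)(C)C(C)(C)C)c(O)c(CCCCCCC=C)c1O[Si](C(C)C)(C(C)C)C(C)C
F4 | step 5 | 2,2'-(tetradec-7-ene-1,14-diyl)bis[6-(tert-butyldimethylsilyloxy)-4-methoxy-5-methyl-3-(triisopropylsilyloxy)phenol] (E/Z mixture) | COc1c(C)c(O[Si](C)(C)C(C)(C)C)c(O)c(CCCCCCC=CCCCCCCc2c(O)c(O[Si](C)(C)C(C)(C)C)c(C)c(OC)c2O[Si](C(C)C)(C(C)C)C(C)C)c1O[Si](C(C)C)(C(C)C)C(C)C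
F5 | step 3 | rac-2,3-dimethoxy-4-(methoxymethoxy)cyclobut-2-en-1-one | COCOC1C(=O)C(OC)=C1OC
F6 | step 3 | rac-2-methoxy-4-(methoxymethoxy)-3-methylcyclobut-2-en-1-one | COCOC1C(=O)C(OC)=C1C
F7 | step 3 | 2,2'-(tetradecane-1,14-diyl)bis[4-methoxy-6-(methoxymethoxy)-5-methyl-3-(triisopropylsilyloxy)phenol] | COCOc1c(C)c(OC)c(O[Si](C(C)C)(C(C)C)C(C)C)c(CCCCCCCCCCCCCCc2c(O)c(OCOC)c(C)c(OC)c2O[Si](C(C)C)(C(C)C)C(C)C)c1O
F8 | step 4 | hexadecanedial | O=CCCCCCCCCCCCCCCC=O
F9 | step 4 | octadeca-1,17-diyne | C#CCCCCCCCCCCCCCCC#C
F10 | step 6 | 3,3'-(tetradecane-1,14-diyl)bis(5-methoxy-6-methylbenzene-1,2,4-triyl) hexaacetate | COc1c(C)c(OC(C)=O)c(OC(C)=O)c(CCCCCCCCCCCCCCc2c(OC(C)=O)c(OC(C)=O)c(C)c(OC)c2OC(C)=O)c1OC(C)=O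
A1 | alternative 1 | dodecane-1,12-diylbis(triphenylphosphonium) dibromide | [Br-].[Br-].c1ccccc1[P+](c1ccccc1)(c1ccccc1)CCCCCCCCCCCC[P+](c1ccccc1)(c1ccccc1)c1ccccc1
A2 | alternative 1 | 2,3,6-tris(benzyloxy)-5-methoxy-4-methylbenzaldehyde | COc1c(C)c(OCc2ccccc2)c(OCc2ccccc2)c(C=O)c1OCc1ccccc1
A3 | alternative 1 | (1Z,13Z)-1,14-bis[2,3,6-tris(benzyloxy)-5-methoxy-4-methylphenyl]tetradeca-1,13-diene | COc1c(C)c(OCc2ccccc2)c(OCc2ccccc2)c(/C=C\CCCCCCCCCC/C=C\c2c(OCc3ccccc3)c(OCc3ccccc3)c(C)c(OC)c2OCc2ccccc2)c1OCc1ccccc1
A4 | alternative 2 | (4E,20E)-tetracosa-4,20-diene-3,22-dione | CCC(=O)/C=C/CCCCCCCCCCCCCC/C=C/C(=O)CC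
A5 | alternative 2 | dimethyl malonate | COC(=O)CC(=O)OC
A6 | alternative 2 | 5,5'-(tetradecane-1,14-diyl)bis(3-hydroxy-2-methylcyclohex-2-en-1-one) | CC1=C(O)CC(CCCCCCCCCCCCCCC2CC(O)=C(C)C(=O)C2)CC1=O
A7 | alternative 3 | 1,2,4-tris(benzyloxy)-3-(but-3-en-1-yl)-5-methoxy-6-methylbenzene | COc1c(C)c(OCc2ccccc2)c(OCc2ccccc2)c(CCC=C)c1OCc1ccccc1
A8 | alternative 3 | cis-cyclooctene | C1CC/C=C\CCC1
A9 | alternative 3 | (3E,11E)-1,14-bis[2,3,6-tris(benzyloxy)-5-methoxy-4-methylphenyl]tetradeca-3,11-diene | COc1c(C)c(OCc2ccccc2)c(OCc2ccccc2)c(CC/C=C/CCCCCC/C=C/CCc2c(OCc3ccccc3)c(OCc3ccccc3)c(C)c(OC)c2OCc2ccccc2)c1OCc1ccccc1
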